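The chair opened on a small charge: 20 mM of free catalyst against 0.20 M of starting material in the flask.

| setting | Tuesday's | Saturday's | Sunday's | flask |
|---|---|---|---|---|
| starting material | 0.13 M | 0.30 M | 0.20 M | 0.20 M |
| coupling partner | 0.14 M | 0.14 M | 0.14 M | 0.140 M |
| free catalyst | 20 mM | 20 mM | 10 mM | 20 mM |
| remark | run made earlier | run made earlier | run made earlier |  |

| run | time / h | target / % | starting material / % |
|---|---|---|---|
| Tuesday's | 5.00 | 11.2 | 4.1 |
| Tuesday's | 10.0 | 20.7 | 0 |
| Tuesday's | 15.0 | 26.1 | 0.6 |
| Tuesday's | 20.0 | 29.4 | 1.3 |
| Tuesday's | 25.0 | 33.8 | 0 |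
| Tuesday's | 30.0 | 34.6 | 0 |
| Saturday's | 2.50 | 3.6 | 19.6 |
| Saturday's | 4.00 | 7.7 | 8.6 |
| Saturday's | 8.00 | 14.1 | 0.2 |
| Saturday's | 12.0 | 19.0 | 0.4 |
| Saturday's | 20.0 | 26.0 | 0 |
| Saturday's | 30.0 | 28.5 | 0.7 |
| Sunday's | 6.00 | 4.8 | 15.5 |
| Sunday's | 12.0 | 8.9 | 4.4 |
| Sunday's | 20.0 | 14.0 | 1.5 |
| Sunday's | 25.0 | 15.7 | 0.2 |
| Sunday's | 30.0 | 17.7 | 2.1 |

(each reading ± 1 percentage point)



1. factor on the rate of making target when 20 % of the starting material are converted if free catalyst is charged twice over
2. factor on the rate when 20 % of the starting material are converted if free catalyst is charged at 200 mM instead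

The first speaker reported that starting material falls pseudo-first-order. Its constant reads 0.613 h⁻¹ in Saturday's run and 0.311 h⁻¹ in Sunday's. That is about twice for twice the catalyst, though the two runs also differ in starting material. She put the flask's look, the moment of 20 % conversion, near 0.364 h.

The secretary, reckoning for himself, proposed to count turnovers. He defined N, the starting material converted at the look per catalyst charged 2.00. Doubling the catalyst gives 1.00, and 200 mM gives 0.200.

He argued that each catalyst keeps its pace, so a smaller N means a shorter time, and catalyst times time stays the same at the look. He took the lag in target for a later catalyst step building up. If that step is still building, its product sees the same catalyst times time, and the factor is near one. If it has caught up, the factor follows the charge. He expected under 2 on doubling, and little more at 200 mM.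

The forecaster disagreed. He gave 2.8 on doubling and 30 at 200 mM, on “an apparent catalyst order near 1.5”.

The simulation gives 1.28 at the doubled charge and 1.60 at 200 mM, where N is 0.200.

    starting material + free catalyst → free catalyst + open intermediate (k = 37.0 M⁻¹ h⁻¹)
    free catalyst + open intermediate ⇌ catalyst intermediate (K = 1.70 M⁻¹, k = 4.00 M⁻¹ h⁻¹)
    coupling partner + catalyst intermediate → free catalyst + target (k = 20.0 M⁻¹ h⁻¹)
    starting material + coupling partner → uncatalysed product (k = 0.150 M⁻¹ h⁻¹)
    free catalyst → spent catalyst (k = 0.0610 h⁻¹)

In the flask the look came at 0.297 h with N at 2.00, while the first step was running on starting material, the mid-point of its turnover falling at 0.962 h. Afterwards, with starting material down to 8.13 % at 4.00 h and open intermediate at 80.7 %, free catalyst went on binding open intermediate, that step having 81 % of its turnover up to 40.0 h behind it at 20.0 h, while coupling partner drew target from catalyst intermediate and target reached 35.5 % at 40.0 h, with spent catalyst at 88.3 %.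

(The data are simulated on assumed constants; the scatter is artificial.)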